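**Plan**

- Retrosynthesis: both arm Z-alkenes are cut last (double Wittig), then the E-alkene between oxolane C4 and its cyclopropane (cross-metathesis), the oxolane O–C2 bond (epoxide opening), the Z-alkene that precedes that epoxide (Wittig) and the C3–CH(OH) bond (aldol). This leaves a 3-vinylhexanal and one cyclopropyl δ-lactone unit that is used twice, once as aldehyde and once as vinyl compound.
- In that unit the cyclopropane CH2 is removed (Simmons–Smith) and then the lactone bonds C3–C2(=O) and O1–C6 are cut together. This excises CO2 and leaves an iodo vinyl epoxide that comes from a cross-metathesis.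
- Enabling feature: in each oxan-2-one ring the oxygen-bearing C6 is bonded to cyclopropane carbon C1′, and C2′ carries the exocyclic oxygenated (or vinylic) carbon. Before cyclopropanation C1′=C2′ is an E-alkene, so C6 is the distal terminus of the η3-allyl unit C6–C1′–C2′ that a terminal vinyl epoxide delivers, and the α-carbon C3 lies three CH2 groups away as a primary carbanion that can take up CO2.
- Forward order: oxan-2-one ring (step 2), cyclopropane (step 3); separately butenolide, trans-vinyl lactone and open-chain aldehyde; the aldol joins them, then Z-alkene, epoxide and oxolane ring (step 16), cross-metathesis with the second lactone unit (step 18), both diene chains at once (step 23).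
- Stereochemistry: lactone C6 from (R)-2-vinyloxirane by 1,3-chirality transfer; cyclopropane by the chiral dioxaborolane; oxolane C5 by the Zn–ProPhenol alkynylation, C4 by trans cuprate addition, C3 and the cyclopropyl carbinol by D-proline, C2 and the side-chain carbinol by hydroxyl-directed epoxidation of the Z-alkene and invertive 5-exo opening; Z-alkenes from unstabilized ylides, the E-alkene from metathesis.

Key step: step 2

Remark: (R)-2-vinyloxirane is taken as the commercial resolved epoxide, and the ligand antipodes in steps 3 and 7 are those that the usual facial models predict for the stated configurations; the mirror-image ligands are equally available.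

**Route**

Step 1
Reactants: 1 5-iodopent-1-ene; 2 (2R)-2-ethenyloxirane
Product: 3 (2R)-2-[(1E)-5-iodopent-1-en-1-yl]oxirane
Conditions: 2 (4 equiv), second-generation Hoveyda–Grubbs catalyst (3 mol%), CH2Cl2, 40 °C
Reagents that add atoms: none
Why: Olefin cross-metathesis of the unhindered terminal alkene with the less reactive vinyl epoxide (in excess) should give mainly the E-alkene with the epoxide stereocenter untouched, the minor Z-isomer being removed by chromatography.

Step 2
Reactants: 3 (2R)-2-[(1E)-5-iodopent-1-en-1-yl]oxirane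
Product: 6 (6R)-6-[(1E)-3-hydroxyprop-1-en-1-yl]oxan-2-one, via alkyllithium 4 (not isolated), via lithium carboxylate 5 (not isolated)
Conditions: t-BuLi (2.05 equiv), pentane–Et2O 3:2, −78 °C; CO2 (gas), −78 to 0 °C; Ar purge; pyridinium p-toluenesulfonate (1.0 equiv), Pd(PPh3)4 (5 mol%), THF, 25 °C
Reagents that add atoms: carbon dioxide, O=C=O
Why: Iodine–lithium exchange gives alkyllithium 4, whose attack on CO2 forms the C3–C2(=O) bond and gives carboxylate 5, the E-alkene making any cyclization of 4 onto the epoxide geometrically impossible. Zerovalent palladium then ionizes the vinyl epoxide with inversion to a syn,syn-η3-allyl complex whose alkoxide is protonated by the pyridinium salt, and the tethered carboxylate attacks the distal allyl terminus anti to palladium to form the O1–C6 bond. The closest known reaction types are the halogen–lithium exchange/carboxylation of primary iodides and the palladium-catalyzed 1,4-addition of carboxylates to vinyl epoxides (Tsuji–Trost lactonization), here run in one flask. The oxan-2-one ring closes in a 6-exo mode on the allyl terminus, the alternative attack at the proximal terminus requiring an eight-membered ring. The new stereocenter C6 arises by double inversion, so the carboxylate enters on the face that the epoxide oxygen left (1,3-chirality transfer, R to R), and the syn,syn allyl geometry fixes the E-alkene of the resulting allylic alcohol. The step needs distal attack without syn–anti allyl isomerization, which ring size, the E-geometry of 3 and the low temperature should secure, and the purge of excess CO2 should prevent diversion to the vinyl cyclic carbonate.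

Step 3
Reactants: 6 (6R)-6-[(1E)-3-hydroxyprop-1-en-1-yl]oxan-2-one
Product: 7 (6R)-6-[(1R,2R)-2-(hydroxymethyl)cyclopropyl]oxan-2-one
Conditions: Et2Zn, CH2I2, DME, (4S,5S)-2-butyl-N,N,N′,N′-tetramethyl-1,3,2-dioxaborolane-4,5-dicarboxamide (1.2 equiv), CH2Cl2, −10 to 25 °C; aq. NH4Cl
Reagents that add atoms: diiodomethane, ICI
Why: Charette asymmetric Simmons–Smith cyclopropanation, in which the zinc alkoxide of the E-allylic alcohol is bound by the chiral dioxaborolane that delivers CH2 to one alkene face (reagent control), the trans ring geometry following from the E-alkene.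

Step 4
Reactants: 7 (6R)-6-[(1R,2R)-2-(hydroxymethyl)cyclopropyl]oxan-2-one
Product: 8 (1R,2R)-2-[(2R)-6-oxooxan-2-yl]cyclopropane-1-carbaldehyde
Conditions: Dess–Martin periodinane, NaHCO3, CH2Cl2, 0 to 25 °C
Reagents that add atoms: none
Why: Dess–Martin oxidation of the primary alcohol should stop at the aldehyde, and the trans-cyclopropanecarbaldehyde is configurationally stable under the buffered conditions.

Step 5
Reactants: 8 (1R,2R)-2-[(2R)-6-oxooxan-2-yl]cyclopropane-1-carbaldehyde (part of the material)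
Product: 9 (6R)-6-[(1R,2S)-2-ethenylcyclopropyl]oxan-2-one
Conditions: Ph3PCH3Br, KN(SiMe3)2, THF, −78 to 0 °C
Reagents that add atoms: methyltriphenylphosphonium bromide, C[P+](c1ccccc1)(c1ccccc1)c1ccccc1.[Br-]
Why: Wittig methylenation, in which the aldehyde should react far faster than the δ-lactone at low temperature and no stereocenter is touched.

Step 6
Reactants: 10 3-[(4-methoxyphenyl)methoxy]propan-1-ol
Product: 11 3-[(4-methoxyphenyl)methoxy]propanal
Conditions: TEMPO (10 mol%), PhI(OAc)2, CH2Cl2, 25 °C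
Reagents that add atoms: none
Why: Oxoammonium (TEMPO) oxidation gives the β-alkoxy aldehyde under non-basic conditions that should avoid β-elimination.

Step 7
Reactants: 11 3-[(4-methoxyphenyl)methoxy]propanal; 12 methyl prop-2-ynoate
Product: 13 methyl (4R)-4-hydroxy-6-[(4-methoxyphenyl)methoxy]hex-2-ynoate
Conditions: 12 (3 equiv), Me2Zn (3 equiv), (S,S)-ProPhenol (10 mol%), Ph3PO (20 mol%), toluene, 4 °C; aq. NH4Cl
Reagents that add atoms: none
Why: Catalytic asymmetric alkynylation with the dinuclear Zn–ProPhenol complex, in which the chiral catalyst binds aldehyde and zinc alkynylide and sets the carbinol center by catalyst control.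

Step 8
Reactants: 13 methyl (4R)-4-hydroxy-6-[(4-methoxyphenyl)methoxy]hex-2-ynoate
Product: 15 (5R)-5-{2-[(4-methoxyphenyl)methoxy]ethyl}furan-2(5H)-one, via Z-hydroxy enoate 14 (not isolated)
Conditions: H2 (1 atm), Lindlar catalyst (Pd/CaCO3, Pb(OAc)2-poisoned), quinoline, EtOAc, 25 °C; then pyridinium p-toluenesulfonate (cat.), CH2Cl2
Reagents that add atoms: none
Why: Lindlar semi-hydrogenation gives the Z-enoate, whose cis γ-hydroxyl lactonizes to the butenolide without touching the stereocenter.

Step 9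
Reactants: 15 (5R)-5-{2-[(4-methoxyphenyl)methoxy]ethyl}furan-2(5H)-one
Product: 16 (4R,5R)-4-ethenyl-5-{2-[(4-methoxyphenyl)methoxy]ethyl}oxolan-2-one
Conditions: CH2=CHMgBr (2 equiv), CuBr·SMe2 (20 mol%), THF, −78 to −40 °C; aq. NH4Cl
Reagents that add atoms: vinylmagnesium bromide, C=C[Mg]Br
Why: Copper-catalyzed conjugate addition of the vinyl Grignard reagent should occur anti to the C5 substituent of the butenolide, which sets C4 trans to C5 by substrate control.

Step 10
Reactants: 16 (4R,5R)-4-ethenyl-5-{2-[(4-methoxyphenyl)methoxy]ethyl}oxolan-2-one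
Product: 18 (3R,4R)-3-ethenyl-N-methoxy-6-[(4-methoxyphenyl)methoxy]-N-methyl-4-[(triethylsilyl)oxy]hexanamide, via hydroxy amide 17 (not isolated)
Conditions: MeNH(OMe)·HCl, Me3Al, CH2Cl2, 0 to 25 °C; aq. potassium sodium tartrate; crude 17: Et3SiCl, imidazole, CH2Cl2, 0 °C
Reagents that add atoms: N,O-dimethylhydroxylamine hydrochloride, CNOC.Cl; chlorotriethylsilane, CC[Si](Cl)(CC)CC
Why: Aluminium-amide aminolysis opens the lactone to the Weinreb amide, and immediate silylation of the freed hydroxyl should prevent relactonization; no stereocenter is affected.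

Step 11
Reactants: 18 (3R,4R)-3-ethenyl-N-methoxy-6-[(4-methoxyphenyl)methoxy]-N-methyl-4-[(triethylsilyl)oxy]hexanamide
Product: 19 (3R,4R)-3-ethenyl-6-[(4-methoxyphenyl)methoxy]-4-[(triethylsilyl)oxy]hexanal
Conditions: i-Bu2AlH, THF, −78 °C; aq. potassium sodium tartrate
Reagents that add atoms: none
Why: Hydride reduction of a Weinreb amide stops at the chelated tetrahedral intermediate and releases the aldehyde on work-up.

Step 12
Reactants: 19 (3R,4R)-3-ethenyl-6-[(4-methoxyphenyl)methoxy]-4-[(triethylsilyl)oxy]hexanal; 8 (1R,2R)-2-[(2R)-6-oxooxan-2-yl]cyclopropane-1-carbaldehyde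
Product: 20 (2R,3S,4R)-3-ethenyl-2-[(R)-hydroxy{(1R,2R)-2-[(2R)-6-oxooxan-2-yl]cyclopropyl}methyl]-6-[(4-methoxyphenyl)methoxy]-4-[(triethylsilyl)oxy]hexanal
Conditions: D-proline (30 mol%), DMF, 4 °C, slow addition of 19 to 8 (1.5 equiv)
Reagents that add atoms: none
Why: Proline-catalyzed direct cross-aldol reaction, in which the E-enamine of the α-unbranched donor 19 adds to the non-enolizable cyclopropyl aldehyde through the hydrogen-bonded Houk–List transition state, so that D-proline should set both new centers (anti, 2R and carbinol R) by catalyst control while the δ-lactone is left alone.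

Step 13
Reactants: 10 3-[(4-methoxyphenyl)methoxy]propan-1-ol
Product: 21 1-[(3-iodopropoxy)methyl]-4-methoxybenzene
Conditions: I2, PPh3, imidazole, CH2Cl2, 0 to 25 °C
Reagents that add atoms: iodine, II
Why: Appel-type iodination of a primary alcohol through the alkoxyphosphonium salt.

Step 14
Reactants: 21 1-[(3-iodopropoxy)methyl]-4-methoxybenzene
Product: 22 {3-[(4-methoxyphenyl)methoxy]propyl}triphenylphosphonium iodide
Conditions: PPh3, MeCN, 80 °C
Reagents that add atoms: triphenylphosphine, c1ccc(cc1)P(c1ccccc1)c1ccccc1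
Why: SN2 quaternization of triphenylphosphine by the primary iodide.

Step 15
Reactants: 20 (the aldol product); 22 {3-[(4-methoxyphenyl)methoxy]propyl}triphenylphosphonium iodide
Product: 23 (6R)-6-[(1R,2R)-2-{(1R,2R,3Z)-1-hydroxy-6-[(4-methoxyphenyl)methoxy]-2-[(3S,4R)-6-[(4-methoxyphenyl)methoxy]-4-[(triethylsilyl)oxy]hex-1-en-3-yl]hex-3-en-1-yl}cyclopropyl]oxan-2-one
Conditions: 22 (3 equiv), NaN(SiMe3)2, THF, −78 to 0 °C; then 20, −78 to −20 °C
Reagents that add atoms: none
Why: Salt-free Wittig reaction of the unstabilized ylide should give the Z-alkene under kinetic control, the excess ylide tolerating the free hydroxyl and the low temperature protecting the α-stereocenter and the lactone.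

Step 16
Reactants: 23 (the Z-homoallylic alcohol)
Product: 25 (6R)-6-[(1R,2R)-2-{(R)-hydroxy[(2S,3R,4S,5R)-4-ethenyl-2-{(1S)-1-hydroxy-3-[(4-methoxyphenyl)methoxy]propyl}-5-{2-[(4-methoxyphenyl)methoxy]ethyl}oxolan-3-yl]methyl}cyclopropyl]oxan-2-one, via cis-epoxide 24 (not isolated)
Conditions: VO(acac)2 (5 mol%), t-BuOOH (decane), CH2Cl2, 0 to 25 °C; then pyridinium p-toluenesulfonate, MeOH, 25 °C
Reagents that add atoms: tert-butyl hydroperoxide, CC(C)(C)OO
Why: Vanadium-catalyzed epoxidation directed by the homoallylic hydroxyl should deliver oxygen to the Z-alkene face that carries the carbinol carbon in the conformer of least 1,3-allylic strain, and after acid removal of the triethylsilyl group the freed hydroxyl opens the cis-epoxide at the nearer carbon in a 5-exo-tet SN2 step with inversion, which sets oxolane C2 (S, trans to C3) and the side-chain carbinol (S).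

Step 17
Reactants: 25 (the oxolane diol)
Product: 26 the bis(tert-butyldimethylsilyl) ether of 25 (both secondary hydroxyls silylated)
Conditions: t-BuMe2SiOTf, 2,6-lutidine, CH2Cl2, −78 to 0 °C
Reagents that add atoms: tert-butyldimethylsilyl trifluoromethanesulfonate, CC(C)(C)[Si](C)(C)OS(=O)(=O)C(F)(F)F
Why: Silyl triflate silylation, reactive enough for the hindered cyclopropyl carbinol and compatible with both lactone and ether groups.

Step 18
Reactants: 26 (the bis-silyl ether); 9 (6R)-6-[(1R,2S)-2-ethenylcyclopropyl]oxan-2-one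
Product: 27 26 in which the oxolane 4-ethenyl group has become (E)-2-{(1S,2R)-2-[(2R)-6-oxooxan-2-yl]cyclopropyl}ethenyl
Conditions: 9 (3 equiv), second-generation Hoveyda–Grubbs catalyst (10 mol%), CH2Cl2, 40 °C
Reagents that add atoms: none
Why: Olefin cross-metathesis of two α-branched terminal alkenes, the only alkenes present, should give the E-1,2-disubstituted alkene under thermodynamic control with the vinylcyclopropane ring intact.

Step 19
Reactants: 27 (the cross-metathesis product)
Product: 28 the diol obtained from 27 by loss of both 4-methoxybenzyl groups (two primary alcohols)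
Conditions: DDQ, CH2Cl2–aq. NaH2PO4/Na2HPO4 (pH 7), 0 °C
Reagents that add atoms: none
Why: Oxidative cleavage of 4-methoxybenzyl ethers by DDQ through the benzylic oxocarbenium ion, which leaves silyl ethers, lactones and the alkene untouched.

Step 20
Reactants: 28 (the diol)
Product: 29 the dialdehyde corresponding to 28 (oxolane 5-CH2CHO and side-chain CH(OSi)CH2CHO)
Conditions: Dess–Martin periodinane, NaHCO3, CH2Cl2, 0 °C
Reagents that add atoms: none
Why: Buffered Dess–Martin oxidation gives both β-oxygenated aldehydes without base-induced β-elimination, and the crude product is used at once.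

Step 21
Reactants: 30 (3Z)-hex-3-en-1-ol
Product: 31 (3Z)-1-iodohex-3-ene
Conditions: I2, PPh3, imidazole, CH2Cl2, 0 °C
Reagents that add atoms: iodine, II
Why: Appel-type iodination of the primary alcohol, which does not isomerize the Z-alkene.

Step 22
Reactants: 31 (3Z)-1-iodohex-3-ene
Product: 32 [(3Z)-hex-3-en-1-yl]triphenylphosphonium iodide
Conditions: PPh3, MeCN, 80 °C
Reagents that add atoms: triphenylphosphine, c1ccc(cc1)P(c1ccccc1)c1ccccc1
Why: SN2 quaternization of triphenylphosphine by the primary iodide.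

Step 23
Reactants: 29 (the dialdehyde); 32 [(3Z)-hex-3-en-1-yl]triphenylphosphonium iodide
Product: 33 the bis(tert-butyldimethylsilyl) ether of the target
Conditions: 32 (3 equiv), NaN(SiMe3)2, THF, −78 to 0 °C; then 29, −78 to 0 °C
Reagents that add atoms: none
Why: Twofold Z-selective Wittig reaction of the unstabilized homoallylic ylide should install both skipped (Z,Z)-dienes in one operation, the aldehydes reacting at −78 °C faster than β-elimination or attack on the lactones.

Step 24
Reactants: 33 (the bis-silyl ether)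
Product: 34 the target, (6R)-6-[(1R,2R)-2-{(R)-hydroxy[(2S,3R,4S,5R)-2-[(1S,3Z,6Z)-1-hydroxynona-3,6-dien-1-yl]-5-[(2Z,5Z)-octa-2,5-dien-1-yl]-4-{(E)-2-[(1S,2R)-2-[(2R)-6-oxooxan-2-yl]cyclopropyl]ethenyl}oxolan-3-yl]methyl}cyclopropyl]oxan-2-one
Conditions: HF·pyridine, pyridine, THF, 0 to 25 °C
Reagents that add atoms: none
Why: Buffered fluoride desilylation removes both silyl ethers without acid or base strong enough to affect the lactones, the cyclopropyl carbinol or the skipped dienes.

**Compound list**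

1 | 5-iodopent-1-ene | C=CCCCI | starting material
2 | (2R)-2-ethenyloxirane | C=C[C@@H]1CO1 | starting material
3 | (2R)-2-[(1E)-5-iodopent-1-en-1-yl]oxirane | ICCC/C=C/[C@@H]1CO1 | intermediate
4 | [(4E)-5-[(2R)-oxiran-2-yl]pent-4-en-1-yl]lithium | [Li]CCC/C=C/[C@@H]1CO1 | intermediate
5 | lithium (5E)-6-[(2R)-oxiran-2-yl]hex-5-enoate | [Li+].[O-]C(=O)CCC/C=C/[C@@H]1CO1 | intermediate
6 | (6R)-6-[(1E)-3-hydroxyprop-1-en-1-yl]oxan-2-one | OC/C=C/[C@H]1CCCC(=O)O1 | intermediate
7 | (6R)-6-[(1R,2R)-2-(hydroxymethyl)cyclopropyl]oxan-2-one | OC[C@@H]1C[C@H]1[C@H]1CCCC(=O)O1 | intermediate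
8 | (1R,2R)-2-[(2R)-6-oxooxan-2-yl]cyclopropane-1-carbaldehyde | O=C[C@@H]1C[C@H]1[C@H]1CCCC(=O)O1 | intermediate
9 | (6R)-6-[(1R,2S)-2-ethenylcyclopropyl]oxan-2-one | C=C[C@@H]1C[C@H]1[C@H]1CCCC(=O)O1 | intermediate
10 | 3-[(4-methoxyphenyl)methoxy]propan-1-ol | COc1ccc(COCCCO)cc1 | starting material
11 | 3-[(4-methoxyphenyl)methoxy]propanal | COc1ccc(COCCC=O)cc1 | intermediate
12 | methyl prop-2-ynoate | C#CC(=O)OC | starting material
13 | methyl (4R)-4-hydroxy-6-[(4-methoxyphenyl)methoxy]hex-2-ynoate | COC(=O)C#C[C@H](O)CCOCc1ccc(OC)cc1 | intermediate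
14 | methyl (2Z,4R)-4-hydroxy-6-[(4-methoxyphenyl)methoxy]hex-2-enoate | COC(=O)/C=C\[C@H](O)CCOCc1ccc(OC)cc1 | intermediate
15 | (5R)-5-{2-[(4-methoxyphenyl)methoxy]ethyl}furan-2(5H)-one | O=C1C=C[C@@H](CCOCc2ccc(OC)cc2)O1 | intermediate
16 | (4R,5R)-4-ethenyl-5-{2-[(4-methoxyphenyl)methoxy]ethyl}oxolan-2-one | O=C1C[C@H](C=C)[C@@H](CCOCc2ccc(OC)cc2)O1 | intermediate
17 | (3R,4R)-3-ethenyl-4-hydroxy-N-methoxy-6-[(4-methoxyphenyl)methoxy]-N-methylhexanamide | CON(C)C(=O)C[C@H](C=C)[C@H](O)CCOCc1ccc(OC)cc1 | intermediate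
18 | (3R,4R)-3-ethenyl-N-methoxy-6-[(4-methoxyphenyl)methoxy]-N-methyl-4-[(triethylsilyl)oxy]hexanamide | CON(C)C(=O)C[C@H](C=C)[C@H](O[Si](CC)(CC)CC)CCOCc1ccc(OC)cc1 | intermediate
19 | (3R,4R)-3-ethenyl-6-[(4-methoxyphenyl)methoxy]-4-[(triethylsilyl)oxy]hexanal | O=CC[C@H](C=C)[C@H](O[Si](CC)(CC)CC)CCOCc1ccc(OC)cc1 | intermediate
20 | (2R,3S,4R)-3-ethenyl-2-[(R)-hydroxy{(1R,2R)-2-[(2R)-6-oxooxan-2-yl]cyclopropyl}methyl]-6-[(4-methoxyphenyl)methoxy]-4-[(triethylsilyl)oxy]hexanal | O=C[C@H]([C@H](C=C)[C@H](O[Si](CC)(CC)CC)CCOCc1ccc(OC)cc1)[C@H](O)[C@@H]1C[C@H]1[C@H]1CCCC(=O)O1 | intermediate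
21 | 1-[(3-iodopropoxy)methyl]-4-methoxybenzene | COc1ccc(COCCCI)cc1 | intermediate
22 | {3-[(4-methoxyphenyl)methoxy]propyl}triphenylphosphonium iodide | COc1ccc(COCCC[P+](c2ccccc2)(c2ccccc2)c2ccccc2)cc1.[I-] | intermediate
23 | (6R)-6-[(1R,2R)-2-{(1R,2R,3Z)-1-hydroxy-6-[(4-methoxyphenyl)methoxy]-2-[(3S,4R)-6-[(4-methoxyphenyl)methoxy]-4-[(triethylsilyl)oxy]hex-1-en-3-yl]hex-3-en-1-yl}cyclopropyl]oxan-2-one | COc1ccc(COCC/C=C\[C@H]([C@H](C=C)[C@H](O[Si](CC)(CC)CC)CCOCc2ccc(OC)cc2)[C@H](O)[C@@H]2C[C@H]2[C@H]2CCCC(=O)O2)cc1 | intermediate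
24 | 23 with the Z-alkene converted into the cis-(2R,3S)-oxirane (C2 on the chain, C3 bearing the 2-[(4-methoxyphenyl)methoxy]ethyl group; oxygen on the face syn to the carbinol carbon) | COc1ccc(COCC[C@@H]2O[C@@H]2[C@H]([C@H](C=C)[C@H](O[Si](CC)(CC)CC)CCOCc2ccc(OC)cc2)[C@H](O)[C@@H]2C[C@H]2[C@H]2CCCC(=O)O2)cc1 | intermediate
25 | (6R)-6-[(1R,2R)-2-{(R)-hydroxy[(2S,3R,4S,5R)-4-ethenyl-2-{(1S)-1-hydroxy-3-[(4-methoxyphenyl)methoxy]propyl}-5-{2-[(4-methoxyphenyl)methoxy]ethyl}oxolan-3-yl]methyl}cyclopropyl]oxan-2-one | COc1ccc(COCC[C@H](O)[C@H]2O[C@H](CCOCc3ccc(OC)cc3)[C@@H](C=C)[C@@H]2[C@H](O)[C@@H]2C[C@H]2[C@H]2CCCC(=O)O2)cc1 | intermediate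
26 | 25 with both secondary hydroxyls as tert-butyldimethylsilyl ethers | COc1ccc(COCC[C@H](O[Si](C)(C)C(C)(C)C)[C@H]2O[C@H](CCOCc3ccc(OC)cc3)[C@@H](C=C)[C@@H]2[C@H](O[Si](C)(C)C(C)(C)C)[C@@H]2C[C@H]2[C@H]2CCCC(=O)O2)cc1 | intermediate
27 | 26 with the oxolane 4-ethenyl group replaced by (E)-2-{(1S,2R)-2-[(2R)-6-oxooxan-2-yl]cyclopropyl}ethenyl | COc1ccc(COCC[C@H](O[Si](C)(C)C(C)(C)C)[C@H]2O[C@H](CCOCc3ccc(OC)cc3)[C@@H](/C=C/[C@@H]3C[C@H]3[C@H]3CCCC(=O)O3)[C@@H]2[C@H](O[Si](C)(C)C(C)(C)C)[C@@H]2C[C@H]2[C@H]2CCCC(=O)O2)cc1 | intermediate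
28 | 27 with both 4-methoxybenzyl ethers cleaved to primary alcohols | OCC[C@H](O[Si](C)(C)C(C)(C)C)[C@H]1O[C@H](CCO)[C@@H](/C=C/[C@@H]2C[C@H]2[C@H]2CCCC(=O)O2)[C@@H]1[C@H](O[Si](C)(C)C(C)(C)C)[C@@H]1C[C@H]1[C@H]1CCCC(=O)O1 | intermediate
29 | the dialdehyde of 28 (both primary alcohols oxidized) | O=CC[C@H](O[Si](C)(C)C(C)(C)C)[C@H]1O[C@H](CC=O)[C@@H](/C=C/[C@@H]2C[C@H]2[C@H]2CCCC(=O)O2)[C@@H]1[C@H](O[Si](C)(C)C(C)(C)C)[C@@H]1C[C@H]1[C@H]1CCCC(=O)O1 | intermediate
30 | (3Z)-hex-3-en-1-ol | CC/C=C\CCO | starting material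
31 | (3Z)-1-iodohex-3-ene | CC/C=C\CCI | intermediate
32 | [(3Z)-hex-3-en-1-yl]triphenylphosphonium iodide | CC/C=C\CC[P+](c1ccccc1)(c1ccccc1)c1ccccc1.[I-] | intermediate
33 | the target with both secondary hydroxyls as tert-butyldimethylsilyl ethers | CC/C=C\C/C=C\C[C@H](O[Si](C)(C)C(C)(C)C)[C@H]1O[C@H](C/C=C\C/C=C\CC)[C@@H](/C=C/[C@@H]2C[C@H]2[C@H]2CCCC(=O)O2)[C@@H]1[C@H](O[Si](C)(C)C(C)(C)C)[C@@H]1C[C@H]1[C@H]1CCCC(=O)O1 | intermediate
34 | (6R)-6-[(1R,2R)-2-{(R)-hydroxy[(2S,3R,4S,5R)-2-[(1S,3Z,6Z)-1-hydroxynona-3,6-dien-1-yl]-5-[(2Z,5Z)-octa-2,5-dien-1-yl]-4-{(E)-2-[(1S,2R)-2-[(2R)-6-oxooxan-2-yl]cyclopropyl]ethenyl}oxolan-3-yl]methyl}cyclopropyl]oxan-2-one (CNP0273074.2) | CC/C=C\C/C=C\C[C@H](O)[C@H]1O[C@H](C/C=C\C/C=C\CC)[C@@H](/C=C/[C@@H]2C[C@H]2[C@H]2CCCC(=O)O2)[C@@H]1[C@H](O)[C@@H]1C[C@H]1[C@H]1CCCC(=O)O1 | target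

**Totals and risks**

Total step count: 24. Longest linear sequence: 15 steps (from 10 through steps 6–12, 15–20, 23 and 24).

Steps most likely to fail:

1. Step 2. The alkyllithium may attack the vinyl epoxide or add twice to CO2. In the palladium stage the allyl complex may lose stereochemical memory by syn–anti isomerization, undergo β-hydride elimination to a dienol, or the alkoxide may start lactone oligomerization. Fallback: setting out from 2, cross-metathesis with commercial methyl hex-5-enoate under the conditions of step 1 should give methyl (5E)-6-[(2R)-oxiran-2-yl]hex-5-enoate F1. Saponification with LiOH (1 equiv, THF–H2O, 0 °C) then gives the lithium carboxylate 5, which is cyclized in the same aqueous THF with Pd(PPh3)4, water serving as the proton source. The route is rejoined at 5 and thus at 6; the C3–C2(=O) bond is then bought with the ester instead of being made from CO2.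

2. Step 12. Enamine formation from the β-branched donor may be slow, so that self-condensation of 19, dehydration of the aldol or a mismatched pairing of catalyst and substrate stereocenters erodes the outcome. Fallback: setting out from 16, Me3Al/EtSH opens the lactone to S-ethyl (3R,4R)-3-ethenyl-4-hydroxy-6-[(4-methoxyphenyl)methoxy]hexanethioate F2, which is silylated (Et3SiCl, imidazole) to S-ethyl (3R,4R)-3-ethenyl-6-[(4-methoxyphenyl)methoxy]-4-[(triethylsilyl)oxy]hexanethioate F3. Enolization with (c-C6H11)2BCl/Et3N to the E-boron enolate and addition to 8 through a Zimmerman–Traxler chair should give the anti aldol S-ethyl (2R,3S,4R)-3-ethenyl-2-[(R)-hydroxy{(1R,2R)-2-[(2R)-6-oxooxan-2-yl]cyclopropyl}methyl]-6-[(4-methoxyphenyl)methoxy]-4-[(triethylsilyl)oxy]hexanethioate F4, with facial control by the adjacent stereocenter or, if needed, by a chiral dialkylboron reagent. Fukuyama reduction (Et3SiH, Pd/C, acetone) converts the thioester into the aldehyde without touching the δ-lactone, and the route is rejoined at 20.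

3. Step 16. Oxygen delivery may be insufficiently face-selective, the ethenyl group may be epoxidized in competition, or the epoxide may be opened by the wrong hydroxyl or the cyclopropyl carbinol may ionize under acid. Fallback: setting out from 23, thiyl-radical equilibration (PhSSPh, hν, benzene) gives the separable (3E)-isomer of 23 F5, and pyridinium p-toluenesulfonate in MeOH removes the silyl group to give the (3E)-diol F6. A syn-oxidative cyclization with CF3CO2ReO3 (from Re2O7 and (CF3CO)2O; 2,6-lutidine, CH2Cl2, low temperature) then adds the ring oxygen and the hydroxyl to the same face of the E-alkene. This gives the same threo ether–carbinol pair and the 2,5-trans ring without an epoxide, and the route is rejoined at 25.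

**Further compounds**

F1 | step 2 | methyl (5E)-6-[(2R)-oxiran-2-yl]hex-5-enoate | COC(=O)CCC/C=C/[C@@H]1CO1
F2 | step 12 | S-ethyl (3R,4R)-3-ethenyl-4-hydroxy-6-[(4-methoxyphenyl)methoxy]hexanethioate | CCSC(=O)C[C@H](C=C)[C@H](O)CCOCc1ccc(OC)cc1
F3 | step 12 | S-ethyl (3R,4R)-3-ethenyl-6-[(4-methoxyphenyl)methoxy]-4-[(triethylsilyl)oxy]hexanethioate | CCSC(=O)C[C@H](C=C)[C@H](O[Si](CC)(CC)CC)CCOCc1ccc(OC)cc1
F4 | step 12 | S-ethyl (2R,3S,4R)-3-ethenyl-2-[(R)-hydroxy{(1R,2R)-2-[(2R)-6-oxooxan-2-yl]cyclopropyl}methyl]-6-[(4-methoxyphenyl)methoxy]-4-[(triethylsilyl)oxy]hexanethioate | CCSC(=O)[C@H]([C@H](C=C)[C@H](O[Si](CC)(CC)CC)CCOCc1ccc(OC)cc1)[C@H](O)[C@@H]1C[C@H]1[C@H]1CCCC(=O)O1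
F5 | step 16 | (3E)-isomer of 23 | COc1ccc(COCC/C=C/[C@H]([C@H](C=C)[C@H](O[Si](CC)(CC)CC)CCOCc2ccc(OC)cc2)[C@H](O)[C@@H]2C[C@H]2[C@H]2CCCC(=O)O2)cc1
F6 | step 16 | (3E)-diol, F5 without the triethylsilyl group | COc1ccc(COCC/C=C/[C@H]([C@H](C=C)[C@H](O)CCOCc2ccc(OC)cc2)[C@H](O)[C@@H]2C[C@H]2[C@H]2CCCC(=O)O2)cc1
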